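**Retrosynthetic overview**

- The strategy rests on ring A carrying the ketone carbon at C1' and a hydroxyl on the neighbouring C6'. This ortho-hydroxyaryl ketone is what results when an aryne C1'≡C6' inserts into the C(=O)–O bond of the ring B propanoic acid (forms C6'–O and C1'–C(=O)).
- Target 33 comes from the tris-MOM ether 32 by acid methanolysis; 32 comes from silyl triflate 15 (aryne 30) and acid 28.
- 15 is made from phloroglucinol: bis-MOM ether, TIPS ether, metalation and prenylation between the MOM ethers, desilylation, carbamate-directed ortho-silylation, triflation.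
- 28 is made from 3-bromo-4,5-dihydroxybenzaldehyde: 4-O-methylation, acetal, MOM ether, Br–Li/Cu prenylation, Meldrum's acid reductive alkylation, decarboxylation.
- No ring is formed: both benzene rings are bought, ring A is elaborated first (longest branch), ring B in parallel, and the two are joined in step 14.

Key step: step 14

Remark: primed locants are ring A (the acyl-bearing phloroglucinol ring), unprimed locants ring B, and prenyl means 3-methylbut-2-en-1-yl; 3-bromo-4,5-dihydroxybenzaldehyde is taken as the commercial entry to ring B, because its bromine marks C5 and its formyl group differentiates the two hydroxyls.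

**Route**

Step 1
Reactants: 1 phloroglucinol
Product: 2 3,5-bis(methoxymethoxy)phenol
Conditions: MOMCl (2.0 equiv), iPr2NEt, DMF, 0 °C to rt
Reagents that add atoms: chloromethyl methyl ether (MOMCl), COCCl
Why: O-alkylation of the threefold-symmetric triol with two equivalents of the α-chloro ether (Williamson-type) should give the bis-ether as the main statistical product, the mono- and tris-ethers being removed by chromatography.

Step 2
Reactants: 2 3,5-bis(methoxymethoxy)phenol
Product: 3 [3,5-bis(methoxymethoxy)phenoxy]triisopropylsilane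
Conditions: TIPSCl, imidazole, DMF, rt
Reagents that add atoms: triisopropylsilyl chloride (TIPSCl), CC(C)[Si](Cl)(C(C)C)C(C)C
Why: Imidazole-mediated silylation caps the last phenol with a bulky group that does not direct metalation and shields its own two ortho C–H bonds.

Step 3
Reactants: 3 [3,5-bis(methoxymethoxy)phenoxy]triisopropylsilane; 4 prenyl bromide
Product: 7 [3,5-bis(methoxymethoxy)-4-prenylphenoxy]triisopropylsilane, via aryllithium 5 (not isolated), via arylcopper 6 (not isolated)
Conditions: n-BuLi, THF, 0 °C to rt; CuI, −40 °C; 4, −78 °C to rt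
Reagents that add atoms: none
Why: Directed ortho-metalation should occur at the C–H flanked by both MOM ethers (double chelation), and the arylcopper formed with CuI should attack the primary carbon of prenyl bromide (SN2 allylic substitution) to give the linear prenyl arene.

Step 4
Reactants: 7 [3,5-bis(methoxymethoxy)-4-prenylphenoxy]triisopropylsilane
Product: 8 3,5-bis(methoxymethoxy)-4-prenylphenol
Conditions: TBAF, THF, 0 °C; aq NH4Cl
Reagents that add atoms: none
Why: Fluoride cleavage of the aryl silyl ether leaves MOM ethers and the prenyl alkene untouched and gives a phenol with a mirror plane through C1 and C4.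

Step 5
Reactants: 8 3,5-bis(methoxymethoxy)-4-prenylphenol
Product: 9 3,5-bis(methoxymethoxy)-4-prenylphenyl N-isopropylcarbamate
Conditions: i-PrNCO, Et3N (cat.), CH2Cl2, rt
Reagents that add atoms: isopropyl isocyanate, CC(C)N=C=O
Why: Base-catalysed addition of the phenol to the isocyanate gives the carbamate that serves both as metalation director and as a phenol mask removable under mild base.

Step 6
Reactants: 9 3,5-bis(methoxymethoxy)-4-prenylphenyl N-isopropylcarbamate
Product: 13 3,5-bis(methoxymethoxy)-4-prenyl-2-(trimethylsilyl)phenyl N-isopropylcarbamate, via N-TBS carbamate 10 (not isolated), via ortho-lithiated N-TBS carbamate 11 (not isolated), via N-TBS C-TMS carbamate 12 (not isolated)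
Conditions: TBSOTf, TMEDA, Et2O, 0 °C to rt; then TMEDA, n-BuLi, −78 °C; TMSCl, −78 °C to rt; cold 1 M aq NaHSO4 (brief)
Reagents that add atoms: chlorotrimethylsilane (TMSCl), C[Si](C)(C)Cl (tert-butyldimethylsilyl triflate, CC(C)(C)[Si](C)(C)OS(=O)(=O)C(F)(F)F, adds only the transient N-silyl group)
Why: In situ N-silylation masks the N–H, carbamate-directed ortho-lithiation then takes place at the C–H flanked by the carbamate and a MOM ether (the two such positions of 9 are equivalent by symmetry, so no regiochemical question arises), TMSCl traps the aryllithium, and the short cold acidic wash removes the N-silyl group without touching the aryl MOM ethers.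

Step 7
Reactants: 13 3,5-bis(methoxymethoxy)-4-prenyl-2-(trimethylsilyl)phenyl N-isopropylcarbamate
Product: 15 3,5-bis(methoxymethoxy)-4-prenyl-2-(trimethylsilyl)phenyl trifluoromethanesulfonate, via silylphenol 14 (not isolated)
Conditions: DBU, Et2NH, MeCN, 40 °C; then PhNTf2, rt
Reagents that add atoms: N-phenylbis(trifluoromethanesulfonimide) (PhNTf2), O=S(=O)(N(c1ccccc1)S(=O)(=O)C(F)(F)F)C(F)(F)F
Why: DBU induces E1cB loss of isopropyl isocyanate from the N–H carbamate (scavenged by Et2NH as a urea), and the liberated ortho-silyl phenol is triflated in the same flask under base, which avoids protodesilylation of the electron-rich aryl silane.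

Step 8
Reactants: 16 3-bromo-4,5-dihydroxybenzaldehyde
Product: 17 3-bromo-5-hydroxy-4-methoxybenzaldehyde
Conditions: MeI (1.1 equiv), Li2CO3, DMF, 40 °C
Reagents that add atoms: iodomethane, CI
Why: The 4-hydroxyl, para to the formyl group and ortho to bromine, is the more acidic one, so the weak base should generate and methylate only that phenoxide (regioselective Williamson etherification).

Step 9
Reactants: 17 3-bromo-5-hydroxy-4-methoxybenzaldehyde
Product: 18 3-bromo-5-(dimethoxymethyl)-2-methoxyphenol
Conditions: HC(OMe)3, MeOH, TsOH·H2O (cat.), rt; Et3N quench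
Reagents that add atoms: trimethyl orthoformate, COC(OC)OC; methanol, CO
Why: Acid-catalysed acetalisation with the orthoformate as water scavenger masks the aldehyde before the organolithium step, and is done before the MOM ether is present so that no acid-labile ether is exposed.

Step 10
Reactants: 18 3-bromo-5-(dimethoxymethyl)-2-methoxyphenol
Product: 19 1-bromo-5-(dimethoxymethyl)-2-methoxy-3-(methoxymethoxy)benzene
Conditions: MOMCl, iPr2NEt, CH2Cl2, 0 °C to rt
Reagents that add atoms: chloromethyl methyl ether (MOMCl), COCCl
Why: O-alkylation of the phenol under basic conditions leaves the dimethyl acetal intact and installs the protecting group that is removed together with those of ring A at the end.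

Step 11
Reactants: 19 1-bromo-5-(dimethoxymethyl)-2-methoxy-3-(methoxymethoxy)benzene; 4 prenyl bromide
Product: 23 4-methoxy-3-(methoxymethoxy)-5-prenylbenzaldehyde, via aryllithium 20 (not isolated), via arylcopper 21 (not isolated), via prenylated acetal 22 (not isolated)
Conditions: n-BuLi, THF, −78 °C; CuI, −78 to −40 °C; 4, −78 to 0 °C; then PPTS, acetone/H2O, rt
Reagents that add atoms: water, O
Why: Bromine–lithium exchange at −78 °C, transmetalation to copper and SN2 allylic substitution place the linear prenyl group at C5, and the benzylic dimethyl acetal is then hydrolysed by PPTS far faster than the aryl MOM ether.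

Step 12
Reactants: 23 4-methoxy-3-(methoxymethoxy)-5-prenylbenzaldehyde; 24 Meldrum's acid
Product: 26 5-[4-methoxy-3-(methoxymethoxy)-5-prenylbenzyl]-2,2-dimethyl-1,3-dioxane-4,6-dione, via arylidene Meldrum's acid 25 (not isolated)
Conditions: Hantzsch ester (diethyl 2,6-dimethyl-1,4-dihydropyridine-3,5-dicarboxylate), L-proline (20 mol%), EtOH, rt
Reagents that add atoms: none
Why: Knoevenagel condensation followed by conjugate hydride transfer from the Hantzsch ester (organocatalytic reductive alkylation) reduces only the strongly electron-poor alkylidene malonate and leaves the prenyl alkene alone.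

Step 13
Reactants: 26 5-[4-methoxy-3-(methoxymethoxy)-5-prenylbenzyl]-2,2-dimethyl-1,3-dioxane-4,6-dione
Product: 28 3-[4-methoxy-3-(methoxymethoxy)-5-prenylphenyl]propanoic acid, via benzylmalonic acid 27 (not isolated)
Conditions: pyridine/H2O (10:1), reflux; citric acid work-up
Reagents that add atoms: water, O
Why: Hydrolytic opening of the Meldrum's acid ring with loss of acetone and decarboxylation of the malonic acid in the pyridine-buffered medium (Doebner-type) gives the propanoic acid without exposing the MOM ether to strong acid.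

Step 14
Reactants: 28 3-[4-methoxy-3-(methoxymethoxy)-5-prenylphenyl]propanoic acid; 15 3,5-bis(methoxymethoxy)-4-prenyl-2-(trimethylsilyl)phenyl trifluoromethanesulfonate
Product: 32 1-[6-hydroxy-2,4-bis(methoxymethoxy)-3-prenylphenyl]-3-[4-methoxy-3-(methoxymethoxy)-5-prenylphenyl]propan-1-one, via caesium carboxylate 29 (not isolated), via aryne 30 (not isolated), via aryl anion ester 31 (not isolated)
Conditions: 15 (1.5 equiv), CsF (4 equiv), THF, 125 °C, sealed tube
Reagents that add atoms: none
Why: Fluoride attacks the trimethylsilyl group of 15 and triflate leaves, giving the 3,5-dialkoxy-4-prenylbenzyne 30 (C1'≡C6'), while CsF also converts acid 28 into carboxylate 29. The carboxylate oxygen adds to C6', and the aryl anion 31 formed at C1' attacks the neighbouring ester carbonyl through a four-membered transition state (an anionic Fries-type 1,3-acyl shift), giving the ketone and the 6'-phenoxide, which is protonated on work-up. The closest known reaction type is the fluoride-induced insertion of arynes into the C–O bond of carboxylic acids, which gives ortho-hydroxyaryl ketones from aliphatic acids and from 3-alkoxybenzynes. No ring is closed and no stereocentre is formed. The step needs oxygen at C6' and acyl at C1': the 2'-alkoxy group beside the triple bond stabilises developing negative charge at C1' inductively and distorts the aryne so that the nucleophile enters at the distal, unhindered C6' (next to C5'–H), as is general for 3-alkoxybenzynes, and the prenyl group is remote from the triple bond. Excess CsF binds the acid proton as bifluoride and the high temperature in THF favours the acyl shift over protonation of 31 to the simple aryl ester.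

Step 15
Reactants: 32 1-[6-hydroxy-2,4-bis(methoxymethoxy)-3-prenylphenyl]-3-[4-methoxy-3-(methoxymethoxy)-5-prenylphenyl]propan-1-one
Product: 33 3,2',4',6'-tetrahydroxy-4-methoxy-3',5-diprenyldihydrochalcone
Conditions: 3 M aq HCl (small volume), MeOH, rt to 40 °C
Reagents that add atoms: none
Why: Acid-catalysed acetal exchange with methanol should remove all three MOM ethers, and dilute acid with short exposure should keep the 3'-prenyl group from cyclising onto a neighbouring phenol to a chroman.

**Compound list**

1 | phloroglucinol | Oc1cc(O)cc(O)c1 | starting material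
2 | 3,5-bis(methoxymethoxy)phenol | COCOc1cc(O)cc(OCOC)c1 | intermediate
3 | [3,5-bis(methoxymethoxy)phenoxy]triisopropylsilane | COCOc1cc(OCOC)cc(O[Si](C(C)C)(C(C)C)C(C)C)c1 | intermediate
4 | prenyl bromide (1-bromo-3-methylbut-2-ene) | CC(C)=CCBr | starting material
5 | [2,6-bis(methoxymethoxy)-4-(triisopropylsilyloxy)phenyl]lithium (not isolated) | [Li]c1c(OCOC)cc(O[Si](C(C)C)(C(C)C)C(C)C)cc1OCOC | intermediate
6 | [2,6-bis(methoxymethoxy)-4-(triisopropylsilyloxy)phenyl]copper (not isolated) | [Cu]c1c(OCOC)cc(O[Si](C(C)C)(C(C)C)C(C)C)cc1OCOC | intermediate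
7 | [3,5-bis(methoxymethoxy)-4-prenylphenoxy]triisopropylsilane | COCOc1cc(O[Si](C(C)C)(C(C)C)C(C)C)cc(OCOC)c1CC=C(C)C | intermediate
8 | 3,5-bis(methoxymethoxy)-4-prenylphenol | COCOc1cc(O)cc(OCOC)c1CC=C(C)C | intermediate
9 | 3,5-bis(methoxymethoxy)-4-prenylphenyl N-isopropylcarbamate | COCOc1cc(OC(=O)NC(C)C)cc(OCOC)c1CC=C(C)C | intermediate
10 | 3,5-bis(methoxymethoxy)-4-prenylphenyl N-(tert-butyldimethylsilyl)-N-isopropylcarbamate (not isolated) | COCOc1cc(OC(=O)N(C(C)C)[Si](C)(C)C(C)(C)C)cc(OCOC)c1CC=C(C)C | intermediate
11 | 2-lithio derivative of 10 (not isolated) | [Li]c1c(OC(=O)N(C(C)C)[Si](C)(C)C(C)(C)C)cc(OCOC)c(CC=C(C)C)c1OCOC | intermediate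
12 | 3,5-bis(methoxymethoxy)-4-prenyl-2-(trimethylsilyl)phenyl N-(tert-butyldimethylsilyl)-N-isopropylcarbamate (not isolated) | C[Si](C)(C)c1c(OC(=O)N(C(C)C)[Si](C)(C)C(C)(C)C)cc(OCOC)c(CC=C(C)C)c1OCOC | intermediate
13 | 3,5-bis(methoxymethoxy)-4-prenyl-2-(trimethylsilyl)phenyl N-isopropylcarbamate | C[Si](C)(C)c1c(OC(=O)NC(C)C)cc(OCOC)c(CC=C(C)C)c1OCOC | intermediate
14 | 3,5-bis(methoxymethoxy)-4-prenyl-2-(trimethylsilyl)phenol (not isolated) | C[Si](C)(C)c1c(O)cc(OCOC)c(CC=C(C)C)c1OCOC | intermediate
15 | 3,5-bis(methoxymethoxy)-4-prenyl-2-(trimethylsilyl)phenyl trifluoromethanesulfonate | C[Si](C)(C)c1c(OS(=O)(=O)C(F)(F)F)cc(OCOC)c(CC=C(C)C)c1OCOC | intermediate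
16 | 3-bromo-4,5-dihydroxybenzaldehyde | O=Cc1cc(O)c(O)c(Br)c1 | starting material
17 | 3-bromo-5-hydroxy-4-methoxybenzaldehyde | COc1c(O)cc(C=O)cc1Br | intermediate
18 | 3-bromo-5-(dimethoxymethyl)-2-methoxyphenol | COC(OC)c1cc(O)c(OC)c(Br)c1 | intermediate
19 | 1-bromo-5-(dimethoxymethyl)-2-methoxy-3-(methoxymethoxy)benzene | COCOc1cc(C(OC)OC)cc(Br)c1OC | intermediate
20 | [5-(dimethoxymethyl)-2-methoxy-3-(methoxymethoxy)phenyl]lithium (not isolated) | [Li]c1cc(C(OC)OC)cc(OCOC)c1OC | intermediate
21 | [5-(dimethoxymethyl)-2-methoxy-3-(methoxymethoxy)phenyl]copper (not isolated) | [Cu]c1cc(C(OC)OC)cc(OCOC)c1OC | intermediate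
22 | 5-(dimethoxymethyl)-2-methoxy-1-(methoxymethoxy)-3-prenylbenzene (not isolated) | COCOc1cc(C(OC)OC)cc(CC=C(C)C)c1OC | intermediate
23 | 4-methoxy-3-(methoxymethoxy)-5-prenylbenzaldehyde | COCOc1cc(C=O)cc(CC=C(C)C)c1OC | intermediate
24 | Meldrum's acid (2,2-dimethyl-1,3-dioxane-4,6-dione) | CC1(C)OC(=O)CC(=O)O1 | starting material
25 | 5-[4-methoxy-3-(methoxymethoxy)-5-prenylbenzylidene]-2,2-dimethyl-1,3-dioxane-4,6-dione (not isolated) | COCOc1cc(C=C2C(=O)OC(C)(C)OC2=O)cc(CC=C(C)C)c1OC | intermediate
26 | 5-[4-methoxy-3-(methoxymethoxy)-5-prenylbenzyl]-2,2-dimethyl-1,3-dioxane-4,6-dione | COCOc1cc(CC2C(=O)OC(C)(C)OC2=O)cc(CC=C(C)C)c1OC | intermediate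
27 | 2-[4-methoxy-3-(methoxymethoxy)-5-prenylbenzyl]malonic acid (not isolated) | COCOc1cc(CC(C(=O)O)C(=O)O)cc(CC=C(C)C)c1OC | intermediate
28 | 3-[4-methoxy-3-(methoxymethoxy)-5-prenylphenyl]propanoic acid | COCOc1cc(CCC(O)=O)cc(CC=C(C)C)c1OC | intermediate
29 | caesium 3-[4-methoxy-3-(methoxymethoxy)-5-prenylphenyl]propanoate (not isolated) | COCOc1cc(CCC(=O)[O-])cc(CC=C(C)C)c1OC.[Cs+] | intermediate
30 | 3,5-bis(methoxymethoxy)-4-prenylbenzyne (not isolated) | COCOC1=C(CC=C(C)C)C(OCOC)=CC#C1 | intermediate
31 | caesium salt of the 2-metalated 3,5-bis(methoxymethoxy)-4-prenylphenyl ester of acid 28 (not isolated) | COCOc1cc(OC(=O)CCc2cc(OCOC)c(OC)c(CC=C(C)C)c2)[c-]c(OCOC)c1CC=C(C)C.[Cs+] | intermediate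
32 | 1-[6-hydroxy-2,4-bis(methoxymethoxy)-3-prenylphenyl]-3-[4-methoxy-3-(methoxymethoxy)-5-prenylphenyl]propan-1-one | COCOc1cc(CCC(=O)c2c(O)cc(OCOC)c(CC=C(C)C)c2OCOC)cc(CC=C(C)C)c1OC | intermediate
33 | 3,2',4',6'-tetrahydroxy-4-methoxy-3',5-diprenyldihydrochalcone | COc1c(O)cc(CCC(=O)c2c(O)cc(O)c(CC=C(C)C)c2O)cc1CC=C(C)C | target

**Step count**

Total step count: 15. Longest linear sequence: 9 steps (steps 1 to 7, 14, 15).

**Steps most likely to fail**

1. Step 14. The aryl anion may be protonated before the acyl shift, so that the reaction stops at the simple aryl ester. Acyl transfer to the hindered C1' beside the MOM ether may be slow, and the product phenoxide may be arylated by a second aryne. The fallback replaces the aryne insertion by directed metalation and acylation; it sets out from 8 and 28 and comes back at 33. Phenol 8 is etherified with MOMCl/iPr2NEt to 1,3,5-tris(methoxymethoxy)-2-prenylbenzene F1. Acid 28 is coupled with MeNHOMe·HCl (EDC·HCl, N-methylmorpholine, CH2Cl2) to the N-methoxy-N-methylamide F2. F1 is lithiated with n-BuLi (THF, 0 °C) at one of its two equivalent C–H bonds between MOM ethers to give [2,4,6-tris(methoxymethoxy)-3-prenylphenyl]lithium F3, which is added to F2 (−78 to 0 °C) to give the tetra-MOM dihydrochalcone F4. Methanolic HCl as in step 15 then removes all four MOM groups and gives 33.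

2. Step 6. n-BuLi/TMEDA may deprotonate the benzylic–allylic CH2 of the prenyl group in competition with the ring, incomplete N-silylation may open the way to an anionic ortho-Fries acyl migration, and silylation of the crowded ring may stall. The fallback uses a halogen and a silyl shift instead of a directed deprotonation; it sets out from 8 and comes back at 15. Phenol 8 is monobrominated ortho to the hydroxyl with NBS (1.0 equiv, CH2Cl2, −78 °C; the two ortho positions are equivalent and the ring is far more nucleophilic than the alkene) to 2-bromo-3,5-bis(methoxymethoxy)-4-prenylphenol F5. F5 is O-silylated with hexamethyldisilazane (THF, reflux) to the trimethylsilyl ether F6. n-BuLi (THF, −78 °C) then causes bromine–lithium exchange and O-to-C 1,3-silyl shift (retro-Brook rearrangement) to lithium 3,5-bis(methoxymethoxy)-4-prenyl-2-(trimethylsilyl)phenoxide F7, which is triflated in the same flask with PhNTf2 to give 15.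

3. Step 11 (the same concern applies to step 3). The arylcopper may attack the tertiary end of the prenyl electrophile (SN2′, reverse-prenyl isomer), the aryllithium may be butylated by the 1-bromobutane formed in the exchange, and some MOM ether may be lost during acetal hydrolysis. The fallback builds the prenyl group by allylation and olefin cross-metathesis; it sets out from 19 and comes back at 23. Aryllithium 20, generated from 19 as in step 11, is quenched with allyl bromide (a symmetrical allyl unit, so no regiochemical issue) to 1-allyl-5-(dimethoxymethyl)-2-methoxy-3-(methoxymethoxy)benzene F8. PPTS in acetone/water gives 3-allyl-4-methoxy-5-(methoxymethoxy)benzaldehyde F9. Cross-metathesis of F9 with excess 2-methylbut-2-ene and the second-generation Grubbs catalyst RuCl2(=CHPh)(H2IMes)(PCy3) (CH2Cl2, 40 °C) converts allyl into prenyl and gives 23.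

**Further compounds**

F1 | step 14 | 1,3,5-tris(methoxymethoxy)-2-prenylbenzene | COCOc1cc(OCOC)c(CC=C(C)C)c(OCOC)c1
F2 | step 14 | N-methoxy-N-methyl-3-[4-methoxy-3-(methoxymethoxy)-5-prenylphenyl]propanamide | COCOc1cc(CCC(=O)N(C)OC)cc(CC=C(C)C)c1OC
F3 | step 14 | [2,4,6-tris(methoxymethoxy)-3-prenylphenyl]lithium | [Li]c1c(OCOC)cc(OCOC)c(CC=C(C)C)c1OCOC
F4 | step 14 | 1-[2,4,6-tris(methoxymethoxy)-3-prenylphenyl]-3-[4-methoxy-3-(methoxymethoxy)-5-prenylphenyl]propan-1-one | COCOc1cc(CCC(=O)c2c(OCOC)cc(OCOC)c(CC=C(C)C)c2OCOC)cc(CC=C(C)C)c1OC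
F5 | step 6 | 2-bromo-3,5-bis(methoxymethoxy)-4-prenylphenol | COCOc1cc(O)c(Br)c(OCOC)c1CC=C(C)C
F6 | step 6 | [2-bromo-3,5-bis(methoxymethoxy)-4-prenylphenoxy]trimethylsilane | COCOc1cc(O[Si](C)(C)C)c(Br)c(OCOC)c1CC=C(C)C
F7 | step 6 | lithium 3,5-bis(methoxymethoxy)-4-prenyl-2-(trimethylsilyl)phenoxide | [Li+].[O-]c1cc(OCOC)c(CC=C(C)C)c(OCOC)c1[Si](C)(C)C
F8 | step 11 | 1-allyl-5-(dimethoxymethyl)-2-methoxy-3-(methoxymethoxy)benzene | COCOc1cc(C(OC)OC)cc(CC=C)c1OC
F9 | step 11 | 3-allyl-4-methoxy-5-(methoxymethoxy)benzaldehyde | COCOc1cc(C=O)cc(CC=C)c1OC
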